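**Retrosynthetic overview**
Numbering: ring B (seven-membered) is C11(=O)–C2(CH3)=C3H–C4H(OH)–C5H–C6(CH3)–C10H2; ring A (five-membered) is C5–C6–C7H2–C8H2–C9(O-aroyl)(i-Pr).
Feature: once C4–OH/C5–H is traced back to a C4=C5 alkene, the C11 carbonyl of ring B lies γ,δ to that alkene across the quaternary C6 (C11–C10–C6–C5=C4), a Claisen retron whose ether oxygen is the C4 oxygen.
Late disconnections: both silyl ethers; C2=C3 (Saegusa–Ito); the C9 aroyl ester (alkoxide acylation); C4–OH/C5–H (hydroboration of C4=C5).
Key disconnection: C6–C10, by ring-expanding Claisen rearrangement of 2-methylideneoxolane 12 (allylic ether O–C4, enol ether C11=C10), made from lactone 11, methallyl carbinol 7 (reagent-controlled allylboration sets C4) and enal 5.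
Ring order: ring A first (ozonolysis/aldol ring contraction of (S)-terpinen-4-ol, which supplies C9), then the temporary oxolane, then ring B in the key step.

Key step: step 8

Assumption: the methyl-bearing C2 centre created in step 5 is carried as a mixture of epimers, which is of no consequence because C2 becomes trigonal in step 18.

**Route**

Step 1
Reactants: 1 (S)-terpinen-4-ol
Product: 2 (S)-terpinen-4-ol triethylsilyl ether
Conditions: TESOTf, 2,6-lutidine, CH2Cl2, 0 °C → rt
Reagents that add atoms: triethylsilyl trifluoromethanesulfonate CC[Si](CC)(CC)OS(=O)(=O)C(F)(F)F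
Why: Silyl triflate/2,6-lutidine silylation is the standard way to cap a hindered tertiary alcohol, and the ether keeps the future C9 oxygen from lactol formation, retro-aldol loss and borane direction later on; no stereocentre is touched.

Step 2
Reactants: 2 (S)-terpinen-4-ol triethylsilyl ether
Product: 4 (3S)-6-oxo-3-(propan-2-yl)-3-(triethylsilyloxy)heptanal, via secondary ozonide 3 (not isolated)
Conditions: O3, CH2Cl2, −78 °C; then PPh3, −78 °C → rt
Reagents that add atoms: ozone [O-][O+]=O
Why: Ozonolysis with reductive work-up cleaves the only C=C bond to the 1,6-keto aldehyde without touching the silyl ether or the stereocentre.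

Step 3
Reactants: 4 (3S)-6-oxo-3-(propan-2-yl)-3-(triethylsilyloxy)heptanal
Product: 5 (5R)-2-methyl-5-(propan-2-yl)-5-(triethylsilyloxy)cyclopent-1-ene-1-carbaldehyde
Conditions: piperidine, AcOH, toluene, 70 °C
Reagents that add atoms: none
Why: Amine/acid-mediated intramolecular aldol condensation (the enamine of the aldehyde adds to the methyl ketone in a five-membered closure, then dehydration) should give the tetrasubstituted cyclopentenecarbaldehyde, i.e. ring A with the formyl carbon as the future C4; the quaternary centre is untouched.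

Step 4
Reactants: 5 (5R)-2-methyl-5-(propan-2-yl)-5-(triethylsilyloxy)cyclopent-1-ene-1-carbaldehyde
Product: 7 (1S)-3-methyl-1-[(5R)-2-methyl-5-(propan-2-yl)-5-(triethylsilyloxy)cyclopent-1-en-1-yl]but-3-en-1-ol, via diisopinocampheylborinate 6 (not isolated)
Conditions: (−)-Ipc2BOMe (from (+)-α-pinene), CH2=C(CH3)CH2MgCl, Et2O, −78 °C → rt; then 5, −78 °C; then NaOH, H2O2, 0 °C → rt
Reagents that add atoms: 2-methylallylmagnesium chloride CC(=C)C[Mg]Cl
Why: Brown asymmetric allylboration through a chair six-membered transition state, in which the (+)-α-pinene-derived borane delivers the methallyl group to the si face of the aldehyde under reagent control, should set the (S) carbinol (future C4) that later relays chirality to C6.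

Step 5
Reactants: 7 (1S)-3-methyl-1-[(5R)-2-methyl-5-(propan-2-yl)-5-(triethylsilyloxy)cyclopent-1-en-1-yl]but-3-en-1-ol
Product: 9 (4S)-2-methyl-4-[(5R)-2-methyl-5-(propan-2-yl)-5-(triethylsilyloxy)cyclopent-1-en-1-yl]butane-1,4-diol (C2 epimers), via bis(9-BBN) adduct 8 (not isolated)
Conditions: 9-BBN (2.5 equiv), THF, 0 °C → rt; then NaOH, H2O2, 0 °C
Reagents that add atoms: hydrogen peroxide OO
Why: Anti-Markovnikov hydroboration–oxidation with the bulky 9-BBN should select the 1,1-disubstituted alkene over the tetrasubstituted ring alkene, and the new methyl-bearing centre (future C2) need not be controlled.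

Step 6
Reactants: 9 (4S)-2-methyl-4-[(5R)-2-methyl-5-(propan-2-yl)-5-(triethylsilyloxy)cyclopent-1-en-1-yl]butane-1,4-diol (C2 epimers)
Product: 11 (5S)-3-methyl-5-[(5R)-2-methyl-5-(propan-2-yl)-5-(triethylsilyloxy)cyclopent-1-en-1-yl]oxolan-2-one (C3 epimers), via lactol 10 (not isolated)
Conditions: TEMPO (cat.), PhI(OAc)2, CH2Cl2, rt
Reagents that add atoms: none
Why: TEMPO/PhI(OAc)2 oxidative lactonisation oxidises the primary alcohol, traps the aldehyde as the lactol with the hindered secondary hydroxyl and oxidises it on to the γ-lactone, so the carbinol C–O bond and its configuration stay intact.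

Step 7
Reactants: 11 (5S)-3-methyl-5-[(5R)-2-methyl-5-(propan-2-yl)-5-(triethylsilyloxy)cyclopent-1-en-1-yl]oxolan-2-one (C3 epimers)
Product: 12 (5S)-3-methyl-2-methylidene-5-[(5R)-2-methyl-5-(propan-2-yl)-5-(triethylsilyloxy)cyclopent-1-en-1-yl]oxolane (C3 epimers)
Conditions: Cp2TiMe2, toluene, 65 °C, dark; filtration through basic Al2O3
Reagents that add atoms: dimethyltitanocene C[Ti](C)(C1C=CC=C1)C1C=CC=C1
Why: Petasis methylenation (Cp2Ti=CH2 generated thermally, oxatitanacyclobutane, cycloreversion) converts the lactone carbonyl into the exocyclic enol ether under non-acidic conditions that spare the allylic ether and the silyl ether.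

Step 8
Reactants: 12 (5S)-3-methyl-2-methylidene-5-[(5R)-2-methyl-5-(propan-2-yl)-5-(triethylsilyloxy)cyclopent-1-en-1-yl]oxolane (C3 epimers)
Product: 13 (6R,9R)-bicyclic ketone: ring B as cyclohept-4-en-11-one (C4=C5) fused at C5–C6 to ring A, with C2–CH3, C6–CH3, C9–i-Pr and C9–OSiEt3 (C2 epimers)
Conditions: xylenes (degassed), Et3N (5 mol%), base-washed sealed tube, 185 °C
Reagents that add atoms: none
Why: On heating, the allyl vinyl ether C10=C11–O–C4–C5=C6 embedded in 12 undergoes a concerted, suprafacial [3,3]-sigmatropic (Claisen) shift that forms C6–C10 and the C11 carbonyl while the allylic O–C4 bond breaks, driven by C=O formation. The closest known reaction type is the thermal ring-expanding Claisen rearrangement of 2-methylidene-5-vinyloxolanes to cyclohept-4-enones. Ring B is closed not by a direct cyclisation but by two-atom ring expansion of the oxolane: the five-membered ether ties the six-centre array into a boat-like, oxygen-bridged transition state and opens as the seven-membered carbocycle forms. The new quaternary stereocentre C6 is controlled by C4 alone, because ring B can hold only a cis C4=C5 bond, so C3 must lie syn to C6 and C10 reaches C6 on the face from which the (4S) C–O bond departs, the face opposite the C9 silyloxy group, giving (6R). The step needs the sigmatropic path to outrun exo-to-endo migration of the enol ether double bond and ionisation of the allylic C4–O bond, which the amine-buffered, apolar, base-washed medium should secure; both C2 epimers converge because C2 is a spectator that is levelled later.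

Step 9
Reactants: 13 (6R,9R)-bicyclic cyclohept-4-en-11-one (C2 epimers)
Product: 14 ethylene ketal (1,3-dioxolane at C11) of 13
Conditions: TMSOCH2CH2OTMS, TMSOTf (5 mol%), CH2Cl2, −78 → −20 °C; pyridine quench
Reagents that add atoms: 1,2-bis(trimethylsilyloxy)ethane C[Si](C)(C)OCCO[Si](C)(C)C
Why: Noyori ketalisation under aprotic conditions at low temperature should mask the ketone against borane without ionising the tertiary allylic silyl ether or moving the C4=C5 bond.

Step 10
Reactants: 14 ethylene ketal of 13
Product: 16 (4S,5S,6R,9R)-C4 alcohol of the ring B ketal (C4–OH cis to C5–H; trans ring fusion; C9–OSiEt3), via C4 alkylborane 15 (not isolated)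
Conditions: BH3·THF, THF, 0 °C → rt; then NaOH, H2O2, 0 °C → rt
Reagents that add atoms: hydrogen peroxide OO
Why: Hydroboration–oxidation places boron on the less substituted C4 and hydrogen on C5 in a syn addition expected on the face opposite the C6 methyl and C9 silyloxy groups, and oxidation with retention then gives the C4 hydroxyl cis to C5–H with the trans ring fusion of the target.

Step 11
Reactants: 16 (4S,5S,6R,9R)-C4 alcohol with C9–OSiEt3
Product: 17 (4S,5S,6R,9R)-C4,C9-diol of the ring B ketal
Conditions: Bu4NF, THF, 45 °C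
Reagents that add atoms: none
Why: Fluoride-induced desilylation frees the tertiary C9 hydroxyl while the ketal and the carbon skeleton are inert to Bu4NF.

Step 12
Reactants: 17 (4S,5S,6R,9R)-C4,C9-diol of the ring B ketal
Product: 18 C4 tert-butyldimethylsilyl ether of 17 (C9–OH free)
Conditions: TBSOTf (1.05 equiv), 2,6-lutidine, CH2Cl2, −78 °C
Reagents that add atoms: tert-butyldimethylsilyl trifluoromethanesulfonate CC(C)(C)[Si](C)(C)OS(=O)(=O)C(F)(F)F
Why: Silylation with a limiting amount of silyl triflate at low temperature should discriminate the secondary C4 hydroxyl from the far more hindered tertiary C9 hydroxyl.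

Step 13
Reactants: 19 4-hydroxybenzoic acid
Product: 20 tert-butyldimethylsilyl 4-(tert-butyldimethylsilyloxy)benzoate
Conditions: TBSCl (2.3 equiv), imidazole, DMF, rt
Reagents that add atoms: tert-butyldimethylsilyl chloride CC(C)(C)[Si](C)(C)Cl
Why: Standard imidazole-mediated silylation caps both the phenol and the carboxylic acid.

Step 14
Reactants: 20 tert-butyldimethylsilyl 4-(tert-butyldimethylsilyloxy)benzoate
Product: 21 4-(tert-butyldimethylsilyloxy)benzoyl chloride
Conditions: (COCl)2, DMF (cat.), CH2Cl2, 0 °C → rt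
Reagents that add atoms: oxalyl chloride O=C(Cl)C(Cl)=O
Why: Oxalyl chloride with catalytic DMF converts a silyl ester directly into the acid chloride under neutral conditions (silyl chloride is expelled), so the aryl silyl ether survives.

Step 15
Reactants: 18 C4 silyl ether with free C9–OH; 21 4-(tert-butyldimethylsilyloxy)benzoyl chloride
Product: 23 C9 4-(tert-butyldimethylsilyloxy)benzoate of 18, via lithium alkoxide 22 (not isolated)
Conditions: n-BuLi, THF, −78 °C; then 21, −78 °C → rt
Reagents that add atoms: none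
Why: O-Acylation of a preformed lithium alkoxide by an aroyl chloride is the established way to esterify hindered tertiary alcohols, the ketal removes any competing enolisable ketone, and C9 keeps its configuration because only the O–H bond reacts.

Step 16
Reactants: 23 C9 aroyl ester, C4 silyl ether, C11 ketal
Product: 24 C11 ketone (C2 epimers) with C4–OTBS and C9 aroyl ester
Conditions: PPTS, acetone–H2O, 50 °C
Reagents that add atoms: water O
Why: Mild acid-catalysed ketal hydrolysis unmasks the C11 ketone under conditions that the silyl ethers and the tertiary benzoate should tolerate.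

Step 17
Reactants: 24 C11 ketone
Product: 25 C11=C2 trimethylsilyl enol ether of 24
Conditions: TMSOTf, Et3N, CH2Cl2, 0 °C
Reagents that add atoms: trimethylsilyl trifluoromethanesulfonate C[Si](C)(C)OS(=O)(=O)C(F)(F)F
Why: Soft enolisation with silyl triflate and excess amine should favour the more substituted C11=C2 silyl enol ether, and the C10 regioisomer is harmless because the quaternary C6 leaves it no β-hydrogen for the next step.

Step 18
Reactants: 25 C11=C2 trimethylsilyl enol ether
Product: 26 bis-silylated target: C2=C3 enone with C4–OTBS and C9 4-(tert-butyldimethylsilyloxy)benzoate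
Conditions: Pd(OAc)2 (1.1 equiv), MeCN, rt
Reagents that add atoms: none
Why: Saegusa–Ito oxidation (palladium enolate, β-hydride elimination toward C3) gives the conjugated endocyclic C2=C3 enone and thereby erases the uncontrolled C2 centre.

Step 19
Reactants: 26 bis-silylated target
Product: 27 target CNP0153637.1
Conditions: HF·pyridine, pyridine, THF, 0 °C → rt
Reagents that add atoms: none
Why: Buffered fluoride cleaves the aryl and the secondary silyl ether in one operation without base or strong acid, which the tertiary ester and the γ-hydroxy enone require.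

**Compound list**
1 | (S)-terpinen-4-ol | CC1=CC[C@](O)(C(C)C)CC1 | starting material
2 | (S)-terpinen-4-ol triethylsilyl ether | CC1=CC[C@](O[Si](CC)(CC)CC)(C(C)C)CC1 | intermediate
3 | secondary ozonide of 2 (not isolated; diastereomers at the trioxolane carbons) | CC12CC[C@@](O[Si](CC)(CC)CC)(C(C)C)CC(OO1)O2 | intermediate
4 | (3S)-6-oxo-3-(propan-2-yl)-3-(triethylsilyloxy)heptanal | O=CC[C@](O[Si](CC)(CC)CC)(C(C)C)CCC(C)=O | intermediate
5 | (5R)-2-methyl-5-(propan-2-yl)-5-(triethylsilyloxy)cyclopent-1-ene-1-carbaldehyde | CC1=C(C=O)[C@](O[Si](CC)(CC)CC)(C(C)C)CC1 | intermediate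
6 | diisopinocampheylborinate of 7 (not isolated) | C=C(C)C[C@H](OB([C@@H]1C[C@@H]2C[C@H]([C@H]1C)C2(C)C)[C@@H]1C[C@@H]2C[C@H]([C@H]1C)C2(C)C)C1=C(C)CC[C@@]1(O[Si](CC)(CC)CC)C(C)C | intermediate
7 | (1S)-3-methyl-1-[(5R)-2-methyl-5-(propan-2-yl)-5-(triethylsilyloxy)cyclopent-1-en-1-yl]but-3-en-1-ol | C=C(C)C[C@H](O)C1=C(C)CC[C@@]1(O[Si](CC)(CC)CC)C(C)C | intermediate
8 | O,C-bis(9-borabicyclo[3.3.1]nonan-9-yl) adduct of 7 (not isolated) | CC(CB1C2CCCC1CCC2)C[C@H](OB1C2CCCC1CCC2)C1=C(C)CC[C@@]1(O[Si](CC)(CC)CC)C(C)C | intermediate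
9 | (4S)-2-methyl-4-[(5R)-2-methyl-5-(propan-2-yl)-5-(triethylsilyloxy)cyclopent-1-en-1-yl]butane-1,4-diol (C2 epimers) | CC(CO)C[C@H](O)C1=C(C)CC[C@@]1(O[Si](CC)(CC)CC)C(C)C | intermediate
10 | lactol: (5S)-3-methyl-5-(cyclopentenyl)oxolan-2-ol (not isolated) | CC1C[C@H](OC1O)C1=C(C)CC[C@@]1(O[Si](CC)(CC)CC)C(C)C | intermediate
11 | (5S)-3-methyl-5-[(5R)-2-methyl-5-(propan-2-yl)-5-(triethylsilyloxy)cyclopent-1-en-1-yl]oxolan-2-one (C3 epimers) | CC1C[C@H](OC1=O)C1=C(C)CC[C@@]1(O[Si](CC)(CC)CC)C(C)C | intermediate
12 | (5S)-3-methyl-2-methylidene-5-[(5R)-2-methyl-5-(propan-2-yl)-5-(triethylsilyloxy)cyclopent-1-en-1-yl]oxolane (C3 epimers) | C=C1O[C@@H](CC1C)C1=C(C)CC[C@@]1(O[Si](CC)(CC)CC)C(C)C | intermediate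
13 | (6R,9R)-bicyclic cyclohept-4-en-11-one: C4=C5, C2–CH3, C6–CH3, C9–i-Pr, C9–OSiEt3 (C2 epimers) | CC1CC=C2[C@](C)(CC[C@@]2(O[Si](CC)(CC)CC)C(C)C)CC1=O | intermediate
14 | C11 ethylene ketal of 13 | CC1CC=C2[C@](C)(CC[C@@]2(O[Si](CC)(CC)CC)C(C)C)CC13OCCO3 | intermediate
15 | C4 alkylborane from 14 (not isolated) | CC1C[C@H](B)[C@@H]2[C@](C)(CC[C@@]2(O[Si](CC)(CC)CC)C(C)C)CC13OCCO3 | intermediate
16 | (4S,5S,6R,9R)-C4 alcohol, C9–OSiEt3, C11 ketal | CC1C[C@H](O)[C@@H]2[C@](C)(CC[C@@]2(O[Si](CC)(CC)CC)C(C)C)CC13OCCO3 | intermediate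
17 | (4S,5S,6R,9R)-C4,C9-diol, C11 ketal | CC1C[C@H](O)[C@@H]2[C@](C)(CC[C@@]2(O)C(C)C)CC13OCCO3 | intermediate
18 | (4S,5S,6R,9R)-C4–OTBS, C9–OH, C11 ketal | CC1C[C@H](O[Si](C)(C)C(C)(C)C)[C@@H]2[C@](C)(CC[C@@]2(O)C(C)C)CC13OCCO3 | intermediate
19 | 4-hydroxybenzoic acid | O=C(O)c1ccc(O)cc1 | starting material
20 | tert-butyldimethylsilyl 4-(tert-butyldimethylsilyloxy)benzoate | CC(C)(C)[Si](C)(C)OC(=O)c1ccc(O[Si](C)(C)C(C)(C)C)cc1 | intermediate
21 | 4-(tert-butyldimethylsilyloxy)benzoyl chloride | CC(C)(C)[Si](C)(C)Oc1ccc(cc1)C(Cl)=O | intermediate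
22 | lithium C9 alkoxide of 18 (not isolated) | CC1C[C@H](O[Si](C)(C)C(C)(C)C)[C@@H]2[C@](C)(CC[C@@]2(O[Li])C(C)C)CC13OCCO3 | intermediate
23 | (4S,5S,6R,9R)-C9 4-(TBSO)benzoate, C4–OTBS, C11 ketal | CC1C[C@H](O[Si](C)(C)C(C)(C)C)[C@@H]2[C@](C)(CC[C@@]2(OC(=O)c2ccc(O[Si](C)(C)C(C)(C)C)cc2)C(C)C)CC13OCCO3 | intermediate
24 | (4S,5S,6R,9R)-C11 ketone, C4–OTBS, C9 4-(TBSO)benzoate (C2 epimers) | CC1C[C@H](O[Si](C)(C)C(C)(C)C)[C@@H]2[C@](C)(CC[C@@]2(OC(=O)c2ccc(O[Si](C)(C)C(C)(C)C)cc2)C(C)C)CC1=O | intermediate
25 | C11=C2 trimethylsilyl enol ether of 24 | CC=1C[C@H](O[Si](C)(C)C(C)(C)C)[C@@H]2[C@](C)(CC[C@@]2(OC(=O)c2ccc(O[Si](C)(C)C(C)(C)C)cc2)C(C)C)CC=1O[Si](C)(C)C | intermediate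
26 | bis-silylated target: C2=C3 enone, C4–OTBS, C9 4-(TBSO)benzoate | CC1=C[C@H](O[Si](C)(C)C(C)(C)C)[C@@H]2[C@](C)(CC[C@@]2(OC(=O)c2ccc(O[Si](C)(C)C(C)(C)C)cc2)C(C)C)CC1=O | intermediate
27 | CNP0153637.1: (3R,3aS,4S,8aR)-4-hydroxy-6,8a-dimethyl-7-oxo-3-(propan-2-yl)-1,2,3,3a,4,7,8,8a-octahydroazulen-3-yl 4-hydroxybenzoate, i.e. (4S,5S,6R,9R) in the numbering above | CC1=C[C@H](O)[C@@H]2[C@](C)(CC[C@@]2(OC(=O)c2ccc(O)cc2)C(C)C)CC1=O | target

**Step count and risks**
Total step count: 19. Longest linear sequence: 17 (steps 1–12 and 15–19; steps 13–14 make the acid chloride).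

Step 8. The thermal shift is slowed by the tetrasubstituted C5=C6 terminus and by the 1,3-interaction between the departing C4–O bond and the C9 isopropyl group. It may therefore be outrun by migration of the exocyclic enol ether double bond into the oxolane ring or by heterolysis of the allylic C4–O bond with loss of chirality transfer. The fallback sets out from 12 and comes back at 13. Compound 12 is treated with i-Bu3Al in CH2Cl2 at −78 °C → rt, the organoaluminium-promoted reductive variant of the ring-expanding Claisen rearrangement. Coordination of the ether oxygen lowers the barrier so that the shift runs far below the temperature of double-bond migration, and the carbonyl is reduced in the same flask by β-hydride transfer, giving the cyclohept-4-en-11-ol F1. Oxidation with Dess–Martin periodinane (NaHCO3, CH2Cl2) returns ketone 13.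

Step 10. Borane may be delivered with poor facial selectivity, since the top face of C4=C5 carries the C9 isopropyl group and the fold of ring B while the bottom face carries the C6 methyl and C9 silyloxy groups. The fallback sets out from 14 and comes back at 17. It moves stereocontrol from the alkene face to the carbonyl group.
- The hydroboration–oxidation is run without regard to the face, giving 16 together with its C4,C5-bis-epimer, the cis-fused alcohol F2.
- The mixture is oxidised with Dess–Martin periodinane to the C4 ketones, the trans-fused ketone F3 and the cis-fused ketone F4.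
- DBU in toluene should equilibrate C5 toward F3, in which the C4 arm stands cis to the C9 oxygen and not to the bulkier isopropyl group.
- HF·pyridine (non-basic, to avoid retro-aldol cleavage) removes the triethylsilyl group to give the β-hydroxy ketone F5.
- Me4NBH(OAc)3 in MeCN/AcOH at −20 °C (Evans–Saksena reduction) delivers hydride intramolecularly from the face of the C9 hydroxyl, which should give the C4 alcohol on the opposite face, i.e. diol 17.

Step 15. Acylation of the congested tertiary C9 alkoxide may stall, or silyl transfer from the aryl silyl ether may compete. The fallback sets out from 14 and comes back at 23. It moves the acylation to the stage where C9 is flanked by the trigonal C5.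
- Bu4NF converts 14 into the tertiary allylic alcohol F6.
- n-BuLi followed by 21 gives the allylic C9 aroyl ester F7.
- BH3·SMe2 at 0 °C (alkene hydroboration is faster than reduction of the hindered aryl ester), then NaBO3·4H2O (mild oxidation that spares the aryl silyl ether), gives the C4 alcohol F8.
- TBSOTf/2,6-lutidine at −78 °C then gives 23.

**Further compounds**
F1 | step 8 | (6R,9R)-bicyclic cyclohept-4-en-11-ol (C4=C5, C9–OSiEt3; C2 and C11 epimers) | CC1CC=C2[C@](C)(CC[C@@]2(O[Si](CC)(CC)CC)C(C)C)CC1O
F2 | step 10 | C4,C5-bis-epimer of 16 (cis-fused C4 alcohol, C9–OSiEt3, C11 ketal) | CC1C[C@@H](O)[C@H]2[C@](C)(CC[C@@]2(O[Si](CC)(CC)CC)C(C)C)CC13OCCO3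
F3 | step 10 | trans-fused C4 ketone (C5 as in the target), C9–OSiEt3, C11 ketal | CC1CC(=O)[C@@H]2[C@](C)(CC[C@@]2(O[Si](CC)(CC)CC)C(C)C)CC13OCCO3
F4 | step 10 | cis-fused C4 ketone (C5 epimer of F3) | CC1CC(=O)[C@H]2[C@](C)(CC[C@@]2(O[Si](CC)(CC)CC)C(C)C)CC13OCCO3
F5 | step 10 | trans-fused C4 ketone with free C9–OH, C11 ketal | CC1CC(=O)[C@@H]2[C@](C)(CC[C@@]2(O)C(C)C)CC13OCCO3
F6 | step 15 | tertiary allylic C9 alcohol (C4=C5), C11 ketal | CC1CC=C2[C@](C)(CC[C@@]2(O)C(C)C)CC13OCCO3
F7 | step 15 | allylic C9 4-(tert-butyldimethylsilyloxy)benzoate (C4=C5), C11 ketal | CC1CC=C2[C@](C)(CC[C@@]2(OC(=O)c2ccc(O[Si](C)(C)C(C)(C)C)cc2)C(C)C)CC13OCCO3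
F8 | step 15 | (4S,5S,6R,9R)-C4 alcohol with C9 4-(tert-butyldimethylsilyloxy)benzoate, C11 ketal | CC1C[C@H](O)[C@@H]2[C@](C)(CC[C@@]2(OC(=O)c2ccc(O[Si](C)(C)C(C)(C)C)cc2)C(C)C)CC13OCCO3
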